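**Assumptions (one line each).** Gibberellin atom numbering (C1–C20) is used in the explanations. Multi-carbon building blocks are numbered as compounds; one-carbon and heteroatom reagents are listed under "Reagents that add atoms". This route is a paper design: no step has been run, and the stereochemical outcomes are argued from analogy.

## Retrosynthetic overview

1. GA98 ⇐ methyl ester 18 ⇐ ring D by ketyl–alkyne cyclisation of 8-propargyl-13-ketone 17 ⇐ conjugate propargylation of C-ring enone 15.
2. Enone 14 (with 2β-OH and 9-H) ⇐ one late Birch reduction cascade on anisole ketone 13; the arene is carried through as a masked C-ring enone.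
3. Ring A and the 19,20-lactone ⇐ α,α′-annulation of indane 7 with 3-chloro-2-(chloromethyl)propene (C10 aldehyde alkylation, lactonisation, lactone-enolate closure).
4. Indanone acid 4 ⇐ Friedel–Crafts closure of (S)-arylsuccinate 3 ⇐ Rh-catalysed enantioselective arylation of symmetric fumarate 2 with 1.
5. Ring order: C (as arene) → B → lactone → A → C dearomatised → D.

## Route

**Step 1**
Reactants: 1, 3-methoxyphenylboronic acid; 2, di-tert-butyl fumarate
Product: 3, di-tert-butyl (S)-2-(3-methoxyphenyl)butanedioate
Conditions: [RhCl(C2H4)2]2 (1.5 mol %), chiral bicyclic diene ligand (3.3 mol %, enantiomer chosen to give S), KOH (10 mol %), dioxane/H2O 10:1, 50 °C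
Reagents that add atoms: none
Why: Rh/chiral-diene asymmetric 1,4-addition (Hayashi–Miyaura) of the aryl group to one enantiotopic face of the symmetric fumarate sets C6, the only stereocentre introduced by a catalyst; all others are relayed from it.

**Step 2**
Reactants: 3
Product: 4, (S)-6-methoxy-3-oxo-2,3-dihydro-1H-indene-1-carboxylic acid
Conditions: Eaton's reagent (P2O5/MsOH), 45 °C; recrystallise to upgrade ee
Reagents that add atoms: none
Why: Acidolysis of both tert-butyl esters followed by intramolecular Friedel–Crafts acylation para to OMe (only the CH2CO2H arm can reach the ring) closes ring B with C10 as ketone, and C6 sees no base.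

**Step 3**
Reactants: 4; 5, methyl bromoacetate
Product: 6, (1S,2S)-6-methoxy-2-(2-methoxy-2-oxoethyl)-3-oxo-2,3-dihydro-1H-indene-1-carboxylic acid (1,2-trans)
Conditions: LiHMDS (2.2 equiv), THF, −78 °C; then 5, −78 → −30 °C
Reagents that add atoms: none (both partners are numbered reactants)
Why: Enolate alkylation of the carboxylate/ketone-enolate dianion occurs at C5 anti to the neighbouring carboxylate (C4 arm trans to C7), and the carboxylate keeps C6 from being deprotonated.

**Step 4**
Reactants: 6
Product: 7, 3-formyl-6-methoxy-2-(2-methoxy-2-oxoethyl)-2,3-dihydro-1H-indene-1-carboxylic acid (C1/C2 as in 6; C3 epimer mixture)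
Conditions: Ph3P(CH2OMe)Cl (4 equiv), KOtBu (5 equiv), THF, 0 °C → rt; then 2 M HCl, THF, rt
Reagents that add atoms: (methoxymethyl)triphenylphosphonium chloride, COC[P+](c1ccccc1)(c1ccccc1)c1ccccc1.[Cl-] (gives C20); water, O (aldehyde oxygen)
Why: Wittig methoxymethylenation and hydrolysis of the aryl-conjugated enol ether homologates the C10 ketone to the C10–CHO (C20) aldehyde; the C10 configuration is irrelevant because it is enolised in the next step.

**Step 5**
Reactants: 7; 8, 3-chloro-2-(chloromethyl)prop-1-ene
Product: 9, 3-[2-(chloromethyl)prop-2-en-1-yl]-3-formyl-6-methoxy-2-(2-methoxy-2-oxoethyl)-2,3-dihydro-1H-indene-1-carboxylic acid (CHO cis to the C2 CH2CO2Me arm, allyl group trans to it, CO2H trans to the C2 arm)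
Conditions: KOtBu (2.2 equiv), THF/t-BuOH, 0 °C; 8 (4 equiv), NaI (cat.)
Reagents that add atoms: none (both partners are numbered reactants)
Why: C-alkylation of the α-aryl aldehyde enolate takes place anti to the adjacent C5 substituent, creating quaternary C10 with C1 trans and C20 cis to the C4 arm, which is the natural A/B-trans arrangement.

**Step 6**
Reactants: 9
Product: 10, tricyclic δ-lactone acid (O–CH2 on C10 and CH2–C=O on C5, cis-fused to the indane; C10 also carries the 2-(chloromethyl)allyl group on the opposite face; 6-CO2H trans to the C5 arm)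
Conditions: NaBH4, MeOH, −20 °C, AcOH quench; then CSA (cat.), PhMe, 60 °C
Reagents that add atoms: none
Why: Chemoselective aldehyde reduction gives C20–OH cis to the CH2CO2Me arm, which lactonises under acid to the 19,20-lactone; acidic closure avoids Williamson attack of the alkoxide on the allylic chloride, and C7 cannot lactonise because it is trans.

**Step 7**
Reactants: 10
Product: 11, α-methyl lactone (C4 epimer mixture)
Conditions: LDA (2.05 equiv), THF, −78 °C; MeI (1.2 equiv), −78 °C
Reagents that add atoms: iodomethane, CI
Why: Enolate methylation of the lactone installs C18 (C4 configuration irrelevant here); at −78 °C MeI outcompetes the tethered allylic chloride, and methylation must come first because C4 becomes a bridgehead in the next step.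

**Step 8**
Reactants: 11
Product: 12, tetracyclic acid with aromatic ring C: ring A closed, 2-methylene, C4 bearing equatorial CH3 and axial lactone carbonyl, 19,20-δ-lactone, A/B trans
Conditions: KHMDS (2.2 equiv), THF, −78 → 0 °C, NaI (cat.)
Reagents that add atoms: none
Why: Intramolecular SN2 alkylation of the tertiary lactone enolate by the allylic chloride (second half of an α,α′-annulation) closes ring A as a bicyclo[3.3.1] lactone; the tether forces C19 axial and cis to C20 with CH3 equatorial, and the ring is trans-fused because C1 and C4 were already trans on ring B.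

**Step 9**
Reactants: 12
Product: 13, the corresponding 2-ketone
Conditions: O3, CH2Cl2/MeOH, −78 °C (Sudan III end-point); Me2S
Reagents that add atoms: ozone, [O-][O+]=O
Why: Ozonolysis cleaves the 1,1-disubstituted alkene much faster than it attacks the anisole ring, unveiling the C2 carbonyl.

**Step 10 (key step)**
Reactants: 13
Product: 14, 2β-hydroxy-13-oxo-8(14)-ene 19,20-lactone 7-acid (rings A/B/C of GA98 with a C-ring enone; 9-H trans to C20)
Conditions: (i) LiOH (3 equiv), THF/H2O, rt, evaporate; (ii) Li (15 equiv), NH3(l)/THF/t-BuOH, −78 → −33 °C, NH4Cl; (iii) 2 M HCl, THF/H2O, rt; esterify promptly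
Reagents that add atoms: water, O (oxygen of the new C13 ketone, from enol-ether hydrolysis)
Why: Birch reduction of the anisole on the lactone-opened tricarboxylate/alkoxide salt (carboxylates are inert to Li/NH3) also reduces the C2 ketone under thermodynamic control to the equatorial 2β-alcohol (the axial epimer would be 1,3-diaxial to both C19 and C20), and the acid work-up hydrolyses the enol ether, conjugates the enone with C9 protonated anti to axial C20 (H9 trans to C20, as in the estradiol methyl ether → 19-nortestosterone sequence), lets C6 settle trans to C4 and recloses the lactone.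

**Step 11**
Reactants: 14
Product: 15, methyl ester of 14
Conditions: TMSCHN2, PhMe/MeOH, 0 °C
Reagents that add atoms: trimethylsilyldiazomethane, C[Si](C)(C)C=[N+]=[N-] (ester CH3 carbon)
Why: Diazoalkane esterification protects C7 under neutral conditions and removes the vinylogous β-keto acid, which could otherwise decarboxylate.

**Step 12**
Reactants: 15; 16, tributyl(propa-1,2-dienyl)stannane
Product: 17, 8-propargyl-13-ketone (propargyl cis to 9-H, trans to C20)
Conditions: BSA (transient 2-O-TMS), CH2Cl2; TiCl4 (2.5 equiv), 16 (3 equiv), −78 → −40 °C; aq HCl work-up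
Reagents that add atoms: none (both partners are numbered reactants)
Why: Lewis-acid-mediated conjugate propargylation (Sakurai-type SE2′ of the allenylstannane) attacks C8 from the face anti to axial C20 and trans to the C9–C10 bond, giving the cis-fused B/C quaternary centre; C7 is pseudo-equatorial and does not block that face.

**Step 13**
Reactants: 17
Product: 18, gibberellin A98 methyl ester
Conditions: SmI2 (4 equiv), HMPA, t-BuOH, THF, 0 °C → rt
Reagents that add atoms: none
Why: Ketyl–alkyne reductive cyclisation (5-exo-dig, the Stork keto-alkyne closure) forms the C13–C16 bond, giving the bridgehead 13-OH and the 16-methylene; the C13 configuration is fixed by the bridge.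

**Step 14**
Reactants: 18
Product: 19, gibberellin A98
Conditions: LiSPr, HMPA, rt; work-up at pH 3
Reagents that add atoms: none
Why: SN2 demethylation of the hindered C7 methyl ester by thiolate leaves the lactone (neopentyl O–CH2) and the acid-sensitive 13-hydroxy-16-ene untouched.

## Compound list

1 | 3-methoxyphenylboronic acid | COc1cccc(c1)B(O)O | starting material
2 | di-tert-butyl fumarate | CC(C)(C)OC(=O)/C=C/C(=O)OC(C)(C)C | starting material
3 | di-tert-butyl (S)-2-(3-methoxyphenyl)butanedioate | COc1cccc(c1)[C@H](CC(=O)OC(C)(C)C)C(=O)OC(C)(C)C | intermediate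
4 | (S)-6-methoxy-3-oxo-2,3-dihydro-1H-indene-1-carboxylic acid | COc1ccc2c(c1)[C@@H](C(=O)O)CC2=O | intermediate
5 | methyl bromoacetate | COC(=O)CBr | starting material
6 | (1S,2S)-6-methoxy-2-(2-methoxy-2-oxoethyl)-3-oxo-indane-1-carboxylic acid | COc1ccc2c(c1)[C@@H](C(=O)O)[C@H](CC(=O)OC)C2=O | intermediate
7 | 3-formyl analogue of 6 (C3 epimers) | COc1ccc2c(c1)[C@@H](C(=O)O)[C@H](CC(=O)OC)C2C=O | intermediate
8 | 3-chloro-2-(chloromethyl)prop-1-ene | ClCC(=C)CCl | starting material
9 | C10-quaternary aldehyde (CHO cis to CH2CO2Me arm) | COc1ccc2c(c1)[C@@H](C(=O)O)[C@H](CC(=O)OC)[C@@]2(C=O)CC(=C)CCl | intermediate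
10 | cis-fused 19,20-δ-lactone acid with 2-(chloromethyl)allyl on C10 | COc1ccc2c(c1)[C@@H](C(=O)O)[C@@H]3CC(=O)OC[C@]23CC(=C)CCl | intermediate
11 | C4-methyl lactone (C4 epimers) | COc1ccc2c(c1)[C@@H](C(=O)O)[C@@H]3C(C)C(=O)OC[C@]23CC(=C)CCl | intermediate
12 | ring-C-aromatic tetracycle, 2-methylene | COc1ccc2c(c1)[C@@H](C(=O)O)[C@@H]3[C@@]4(C)CC(=C)C[C@@]23COC4=O | intermediate
13 | ring-C-aromatic tetracycle, 2-ketone | COc1ccc2c(c1)[C@@H](C(=O)O)[C@@H]3[C@@]4(C)CC(=O)C[C@@]23COC4=O | intermediate
14 | 2β-hydroxy-13-oxo-8(14)-ene lactone acid | O=C1CC[C@@H]2C(=C1)[C@@H](C(=O)O)[C@@H]3[C@@]4(C)C[C@@H](O)C[C@@]23COC4=O | intermediate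
15 | methyl ester of 14 | O=C1CC[C@@H]2C(=C1)[C@@H](C(=O)OC)[C@@H]3[C@@]4(C)C[C@@H](O)C[C@@]23COC4=O | intermediate
16 | tributyl(propa-1,2-dienyl)stannane | C=C=C[Sn](CCCC)(CCCC)CCCC | starting material
17 | 8-propargyl-13-ketone methyl ester | O=C1CC[C@@H]2[C@@](C1)(CC#C)[C@@H](C(=O)OC)[C@@H]3[C@@]4(C)C[C@@H](O)C[C@@]23COC4=O | intermediate
18 | gibberellin A98 methyl ester | C=C1C[C@]23C[C@@]1(O)CC[C@H]2[C@]12COC(=O)[C@](C)(C[C@@H](O)C1)[C@H]2[C@@H]3C(=O)OC | intermediate
19 | gibberellin A98 | C=C1C[C@]23C[C@@]1(O)CC[C@H]2[C@]12COC(=O)[C@](C)(C[C@@H](O)C1)[C@H]2[C@@H]3C(=O)O | target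

## Summary

Total steps: 14. Longest linear sequence: 14 (fully linear from 1 and 2).

Three steps most likely to fail, each with a fallback that changes the approach:

1. **Step 10 (Birch cascade).** The risks are incomplete or unselective C2 reduction, a wrong C9 epimer, and decarboxylation of the vinylogous β-keto acid. Fallback: separate the jobs. Reduce the C2 ketone of 13 kinetically (L-selectride gives the axial alcohol), invert by Mitsunobu to 2β and silylate. Then run a plain Birch reduction on the dicarboxylate, hydrolyse only to the β,γ-enone, esterify, and conjugate the enone as the ester.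
2. **Step 12 (conjugate propargylation at the hindered C8).** The β-carbon is flanked by two branched carbons and the addition may stall or go 1,2. Fallback: enone–allene [2+2] photocycloaddition on 15, which is insensitive to β-substitution, followed by a cyclobutane-to-bicyclo[3.2.1]octane rearrangement to build ring D. Alternatively, add an allyl or propargyl metal 1,2 to C13 and relay it to C8 by anionic oxy-Cope.
3. **Step 8 (lactone-enolate closure of ring A).** The bridged transition state may be too strained or the tertiary enolate too slow. Fallback: do not lactonise in step 6; protect C20–OH as a silyl ether and close ring A with the acyclic ester enolate. Then methylate the C4 ester enolate (equatorial attack gives the axial CO2Me cis to C20, as in podocarpate-type alkylations) and lactonise on desilylation.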